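**Plan**
- Retrosynthetic cuts: first, the bond from C2' of ring B to the prenyl CH2, by a retro-Claisen step back to a 1,1-dimethylallyl ether on the C3' oxygen. Second, the C2–C3 bond of ring C, back to a C2–H bond and a diazo group on C3. Third, the O1–C2 bond, back to a phenol and a benzylic alcohol.
- Enabling feature: C2 is α to the ring oxygen O1 and benzylic to ring B, whose C4' oxygen lies para to it. In the open form A-ring–O1–CH2–B-ring its C–H bonds are therefore the most hydridic in the molecule. They sit 1,6 to C3, which can carry a metal carbene because it is the α-carbon of the C4 ketone.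
- Forward order: rings A and B are bought as arenes and joined through O1. The acetyl group becomes COCHN2, and ring C closes by enantioselective C–H insertion. The C5 unit, parked on the C3' oxygen as protecting group and prenyl source in one, then moves to C2', and the remaining groups fall in one pot.
- Stereochemistry: C2 (S) is the only stereocentre. The chiral dirhodium catalyst sets it by selecting the pro-S hydrogen of the OCH2 group, with retention, and no later step uses base.

Key step: step 8

Assumption: of the two mirror-image catalysts made from tert-leucine, whichever gives the (2S) product in a pilot run is used in step 8.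

**Step 1**
Reactants: 1 3,4-dihydroxybenzaldehyde
Product: 2 3-hydroxy-4-(methoxymethoxy)benzaldehyde
Conditions: MOMCl (1.0 equiv), K2CO3 (1.1 equiv), acetone, 0 °C to rt
Reagents that add atoms: chloromethyl methyl ether (MOMCl), COCCl
Why: The 4-OH, para to the formyl group, is the more acidic phenol, so one equivalent of weak base forms only the 4-phenoxide, which is alkylated (regioselective Williamson-type O-alkylation).

**Step 2**
Reactants: 3 2-methylbut-3-en-2-ol
Product: 4 tert-butyl 2-methylbut-3-en-2-yl carbonate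
Conditions: n-BuLi, THF, 0 °C; Boc2O, 0 °C to rt; water quench
Reagents that add atoms: di-tert-butyl dicarbonate (Boc2O), CC(C)(C)OC(=O)OC(=O)OC(C)(C)C
Why: The lithium alkoxide of the tertiary allylic alcohol is acylated by Boc2O to give the mixed carbonate (alkoxycarbonylation of an alkoxide).

**Step 3**
Reactants: 2 3-hydroxy-4-(methoxymethoxy)benzaldehyde; 4 tert-butyl 2-methylbut-3-en-2-yl carbonate
Product: 5 4-(methoxymethoxy)-3-(2-methylbut-3-en-2-yloxy)benzaldehyde
Conditions: Pd(PPh3)4 (3 mol %), THF, 0 °C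
Reagents that add atoms: none
Why: In this Tsuji–Trost O-allylation zerovalent palladium ionises 4 with loss of CO2, the released tert-butoxide deprotonates the phenol, and under kinetic control at low temperature the phenoxide attacks the more substituted terminus of the 1,1-dimethyl-π-allyl complex to give the tertiary ether.

**Step 4**
Reactants: 5 4-(methoxymethoxy)-3-(2-methylbut-3-en-2-yloxy)benzaldehyde
Product: 6 [4-(methoxymethoxy)-3-(2-methylbut-3-en-2-yloxy)phenyl]methanol
Conditions: NaBH4, MeOH, 0 °C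
Reagents that add atoms: none
Why: Borohydride 1,2-reduction of the aldehyde leaves the acetal, the tertiary allyl ether and the vinyl group untouched.

**Step 5**
Reactants: 7 2,4,6-trihydroxyacetophenone (dried)
Product: 8 1-[2,4-bis(tert-butyldimethylsilyloxy)-6-hydroxyphenyl]ethan-1-one
Conditions: TBSCl (2.1 equiv), imidazole, CH2Cl2/DMF, 0 °C
Reagents that add atoms: tert-butyldimethylsilyl chloride (TBSCl), CC(C)(C)[Si](C)(C)Cl
Why: Silylation should stop at the bis-ether because the last ortho OH is held in a hydrogen bond to the acetyl carbonyl, the same selectivity that is standard for bis-protection of this ketone.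

**Step 6**
Reactants: 6 [4-(methoxymethoxy)-3-(2-methylbut-3-en-2-yloxy)phenyl]methanol; 8 1-[2,4-bis(tert-butyldimethylsilyloxy)-6-hydroxyphenyl]ethan-1-one
Product: 9 1-[2,4-bis(tert-butyldimethylsilyloxy)-6-{[4-(methoxymethoxy)-3-(2-methylbut-3-en-2-yloxy)phenyl]methoxy}phenyl]ethan-1-one
Conditions: PPh3, DIAD, THF, 0 °C to rt
Reagents that add atoms: none
Why: In this Mitsunobu etherification the acidic chelated phenol displaces the oxyphosphonium salt of the primary benzylic alcohol under neutral conditions that spare the aryl silyl ethers, the acetal and the tertiary allyl ether.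

**Step 7**
Reactants: 9 1-[2,4-bis(tert-butyldimethylsilyloxy)-6-{[4-(methoxymethoxy)-3-(2-methylbut-3-en-2-yloxy)phenyl]methoxy}phenyl]ethan-1-one
Product: 11 2-diazo-1-[2,4-bis(tert-butyldimethylsilyloxy)-6-{[4-(methoxymethoxy)-3-(2-methylbut-3-en-2-yloxy)phenyl]methoxy}phenyl]ethan-1-one, via trifluoroacetyl diketone 10 (not isolated)
Conditions: LiHMDS (1.1 equiv), THF, −78 °C; CF3CO2CH2CF3, −78 °C, 10 min; cold dilute aq. HCl wash; then p-ABSA, Et3N, H2O (1 equiv), MeCN, rt
Reagents that add atoms: 4-acetamidobenzenesulfonyl azide (p-ABSA), CC(=O)Nc1ccc(cc1)S(=O)(=O)N=[N+]=[N-]; 2,2,2-trifluoroethyl trifluoroacetate, O=C(OCC(F)(F)F)C(F)(F)F (its CF3CO group is kept only in 10)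
Why: In this detrifluoroacetylative diazo transfer of the Regitz type the kinetic enolate of the methyl ketone is trifluoroacetylated to 10, which takes up N2 from the sulfonyl azide and passes its CF3CO group to the sulfonamide, while the short enolate lifetime at −78 °C should prevent silyl migration between oxygens.

**Step 8**
Reactants: 11 2-diazo-1-[2,4-bis(tert-butyldimethylsilyloxy)-6-{[4-(methoxymethoxy)-3-(2-methylbut-3-en-2-yloxy)phenyl]methoxy}phenyl]ethan-1-one
Product: 13 (2S)-5,7-bis(tert-butyldimethylsilyloxy)-2-[4-(methoxymethoxy)-3-(2-methylbut-3-en-2-yloxy)phenyl]chroman-4-one, via rhodium carbenoid 12 (not isolated)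
Conditions: Rh2(PTTL)4 (1 mol %, the enantiomer that delivers (2S)-13), 4 Å MS, CH2Cl2, 0 °C, syringe-pump addition of 11 (final 0.01 M)
Reagents that add atoms: none
Why: Rh2(PTTL)4 expels N2 from 11 to give the electrophilic carbenoid 12, whose carbene carbon (the future C3) inserts into one C–H bond of the O1–CH2–aryl group (the future C2) through a concerted, asynchronous three-centre transition state with hydride-transfer character and retention at carbon. The closest known reaction type is the enantioselective intramolecular C–H insertion of 2-alkoxyaryl α-diazoketones to chroman-4-ones under chiral divalent-rhodium carboxylates, backed by the analogous insertion into aryl benzyl ethers that gives 2-aryl-2,3-dihydrobenzofurans. Ring C closes in the 1,6-insertion mode to a six-membered ring, because the 1,5 position is O1 itself and bears no hydrogen, while the sp2 atoms C4, C4a and C8a hold the carbene carbon over the CH2 group. C2 is the only new stereocentre and is controlled by the catalyst alone: the pocket formed by the four N-phthaloyl-tert-leucinate ligands tells the two enantiotopic hydrogens apart, and replacement of the pro-S hydrogen gives the (2S) product. The step needs C–H insertion to win over oxonium-ylide formation at O1 with 1,2-benzyl shift, over attack on the second ortho substituent and over cyclopropanation; the substrate secures this by the low basicity of O1 (lone pair shared with the acyl-bearing ring A), by the C4' oxygen para to the CH2 group that makes these C–H bonds the most hydridic ones, by the silyl group on the C5 oxygen that offers no α C–H bond and screens that oxygen, and by holding the C5 unit as a vinyl group on a quaternary carbon at the remote meta oxygen instead of as a nucleophilic prenyl alkene next to the reacting carbon. Slow addition at high dilution keeps carbene dimerisation and intermolecular reactions down.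

**Step 9**
Reactants: 13 (2S)-5,7-bis(tert-butyldimethylsilyloxy)-2-[4-(methoxymethoxy)-3-(2-methylbut-3-en-2-yloxy)phenyl]chroman-4-one
Product: 15 (2S)-5,7-bis(tert-butyldimethylsilyloxy)-2-[3-hydroxy-4-(methoxymethoxy)-2-(3-methylbut-2-en-1-yl)phenyl]chroman-4-one, via ortho-dienone 14 (not isolated)
Conditions: degassed PhMe (0.05 M), 110 °C, sealed tube
Reagents that add atoms: none
Why: In this aromatic Claisen rearrangement the [3,3] shift of the 1,1-dimethylallyl aryl ether delivers its terminal CH2 to C2', the only ortho position that bears hydrogen (C4' is blocked by OMOM), inverts the unit to a normal prenyl group and frees the 3'-OH on tautomerisation of 14, and the gem-dimethyl group lowers the barrier enough for neutral toluene, a medium with neither acid nor base in which C2 should stay intact.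

**Step 10**
Reactants: 15 (2S)-5,7-bis(tert-butyldimethylsilyloxy)-2-[3-hydroxy-4-(methoxymethoxy)-2-(3-methylbut-2-en-1-yl)phenyl]chroman-4-one
Product: 17 (2S)-2-[3,4-dihydroxy-2-(3-methylbut-2-en-1-yl)phenyl]-5,7-dihydroxychroman-4-one, via 4'-O-methoxymethyl ether 16 (not isolated)
Conditions: KHF2 (4 equiv), MeOH, rt, polypropylene vessel; then aq. HCl (to ca. 1 M), MeOH, 40 °C, short contact time
Reagents that add atoms: none
Why: Weakly acidic bifluoride cleaves the two aryl silyl ethers without building up phenoxide, so ring C cannot open by retro-oxa-Michael or quinone-methide pathways, and a brief acid-catalysed transacetalisation with methanol then removes the MOM group under conditions that ortho-prenylphenols commonly tolerate.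

**Compound list**
1 | 3,4-dihydroxybenzaldehyde | O=Cc1ccc(O)c(O)c1 | starting material
2 | 3-hydroxy-4-(methoxymethoxy)benzaldehyde | O=Cc1ccc(OCOC)c(O)c1 | intermediate
3 | 2-methylbut-3-en-2-ol | C=CC(C)(C)O | starting material
4 | tert-butyl 2-methylbut-3-en-2-yl carbonate | C=CC(C)(C)OC(=O)OC(C)(C)C | intermediate
5 | 4-(methoxymethoxy)-3-(2-methylbut-3-en-2-yloxy)benzaldehyde | C=CC(C)(C)Oc1cc(C=O)ccc1OCOC | intermediate
6 | [4-(methoxymethoxy)-3-(2-methylbut-3-en-2-yloxy)phenyl]methanol | C=CC(C)(C)Oc1cc(CO)ccc1OCOC | intermediate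
7 | 2,4,6-trihydroxyacetophenone | CC(=O)c1c(O)cc(O)cc1O | starting material
8 | 1-[2,4-bis(tert-butyldimethylsilyloxy)-6-hydroxyphenyl]ethan-1-one | CC(=O)c1c(O)cc(O[Si](C)(C)C(C)(C)C)cc1O[Si](C)(C)C(C)(C)C | intermediate
9 | 1-[2,4-bis(tert-butyldimethylsilyloxy)-6-{[4-(methoxymethoxy)-3-(2-methylbut-3-en-2-yloxy)phenyl]methoxy}phenyl]ethan-1-one | CC(=O)c1c(OCc2ccc(OCOC)c(OC(C)(C)C=C)c2)cc(O[Si](C)(C)C(C)(C)C)cc1O[Si](C)(C)C(C)(C)C | intermediate
10 | 1-[2,4-bis(tert-butyldimethylsilyloxy)-6-{[4-(methoxymethoxy)-3-(2-methylbut-3-en-2-yloxy)phenyl]methoxy}phenyl]-4,4,4-trifluorobutane-1,3-dione | O=C(CC(=O)C(F)(F)F)c1c(OCc2ccc(OCOC)c(OC(C)(C)C=C)c2)cc(O[Si](C)(C)C(C)(C)C)cc1O[Si](C)(C)C(C)(C)C | intermediate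
11 | 2-diazo-1-[2,4-bis(tert-butyldimethylsilyloxy)-6-{[4-(methoxymethoxy)-3-(2-methylbut-3-en-2-yloxy)phenyl]methoxy}phenyl]ethan-1-one | [N-]=[N+]=CC(=O)c1c(OCc2ccc(OCOC)c(OC(C)(C)C=C)c2)cc(O[Si](C)(C)C(C)(C)C)cc1O[Si](C)(C)C(C)(C)C | intermediate
12 | rhodium carbenoid of 11 (Rh=CH–C(=O)–aryl; the ligand shell of Rh2(PTTL)4 is left out of the SMILES) | [Rh]=CC(=O)c1c(OCc2ccc(OCOC)c(OC(C)(C)C=C)c2)cc(O[Si](C)(C)C(C)(C)C)cc1O[Si](C)(C)C(C)(C)C | intermediate
13 | (2S)-5,7-bis(tert-butyldimethylsilyloxy)-2-[4-(methoxymethoxy)-3-(2-methylbut-3-en-2-yloxy)phenyl]chroman-4-one | C=CC(C)(C)Oc1cc([C@@H]2CC(=O)c3c(O[Si](C)(C)C(C)(C)C)cc(O[Si](C)(C)C(C)(C)C)cc3O2)ccc1OCOC | intermediate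
14 | (2S)-5,7-bis(tert-butyldimethylsilyloxy)-2-[4-(methoxymethoxy)-6-(3-methylbut-2-en-1-yl)-5-oxocyclohexa-1,3-dien-1-yl]chroman-4-one (transient, ring carbon bearing the prenyl group undefined) | CC(C)=CCC1C(=O)C(OCOC)=CC=C1[C@@H]2CC(=O)c3c(O[Si](C)(C)C(C)(C)C)cc(O[Si](C)(C)C(C)(C)C)cc3O2 | intermediate
15 | (2S)-5,7-bis(tert-butyldimethylsilyloxy)-2-[3-hydroxy-4-(methoxymethoxy)-2-(3-methylbut-2-en-1-yl)phenyl]chroman-4-one | CC(C)=CCc1c([C@@H]2CC(=O)c3c(O[Si](C)(C)C(C)(C)C)cc(O[Si](C)(C)C(C)(C)C)cc3O2)ccc(OCOC)c1O | intermediate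
16 | (2S)-5,7-dihydroxy-2-[3-hydroxy-4-(methoxymethoxy)-2-(3-methylbut-2-en-1-yl)phenyl]chroman-4-one | CC(C)=CCc1c([C@@H]2CC(=O)c3c(O)cc(O)cc3O2)ccc(OCOC)c1O | intermediate
17 | (2S)-2-[3,4-dihydroxy-2-(3-methylbut-2-en-1-yl)phenyl]-5,7-dihydroxychroman-4-one | CC(C)=CCc1c([C@@H]2CC(=O)c3c(O)cc(O)cc3O2)ccc(O)c1O | target

**Step count**
Total steps: 10. Longest linear sequence: 8 (steps 1, 3, 4, 6, 7, 8, 9, 10).

**Steps most likely to fail**

1. **Step 8.** The lone pair of O1 may capture the carbenoid (oxonium-ylide formation followed by a 1,2-shift of the benzyl group), or the catalyst may discriminate poorly between the two enantiotopic C–H bonds. The fallback closes ring C at O1–C2 instead and takes the stereocentre from an asymmetric aldol addition.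
   - It sets out from 8 and 5.
   - Me3SiOTf/Et3N (CH2Cl2, 0 °C) should convert 8 into the bis(trimethylsilyl) enol ether F1.
   - An enantioselective Mukaiyama aldol addition of F1 to aldehyde 5 follows, under an N-tosyl-tryptophan-derived B-butyloxazaborolidinone (EtCN, −78 °C, antipode chosen for the R product). It should give the silylated (R)-aldol adduct F2.
   - Citric acid in MeOH removes both O–SiMe3 groups to give the (R)-β-hydroxy ketone F3.
   - An intramolecular Mitsunobu etherification (PPh3, DIAD, toluene, 0 °C) displaces the benzylic oxygen with inversion and comes back to the route at 13.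

2. **Step 9.** Heat may open and reclose ring C and so erode C2, the allyl unit may migrate onward by a Cope shift, or the tertiary allyl ether may ionise with loss of the C5 unit. The fallback moves the sigmatropic shift ahead of the creation of the stereocentre.
   - It sets out from 9.
   - Heating 9 in toluene (110 °C) should give, through the ortho-dienone F4, the 2-prenyl-3-hydroxybenzyl ether F5.
   - TBSCl/imidazole gives the tris-silyl ether F6.
   - The operations of step 7 give, through the trifluoroacetyl diketone F7, the diazoketone F8.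
   - The appropriate enantiomer of Rh2(PTTL)4 under the conditions of step 8 gives, through the rhodium carbenoid F9, the (2S)-flavanone F10. Here the bulk of the catalyst and the flanking of the trisubstituted alkene by the silyl ether must hold off cyclopropanation.
   - KHF2 in MeOH removes all three silyl groups and the route is rejoined at 16.

3. **Step 3.** The phenoxide may attack the unsubstituted terminus of the π-allyl complex, or palladium may re-ionise the branched ether and let it drift to the linear prenyl ether. Either would put the wrong carbon substituent on C2' in step 9. The fallback avoids any π-allyl intermediate by using a copper-catalysed propargylic substitution followed by semihydrogenation.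
   - It sets out from 2.
   - 3-Chloro-3-methylbut-1-yne, DBU and CuCl2 (cat.) in MeCN at 0 °C should give the 1,1-dimethylpropargyl ether F11.
   - H2 (1 atm) over Pd/CaCO3 poisoned with Pb(OAc)2, with quinoline in EtOAc, reduces the alkyne to the vinyl group and comes back to the route at 5. Step 2 is then not needed.

**Further compounds**
F1 | step 8 | {1-[2,4-bis(tert-butyldimethylsilyloxy)-6-(trimethylsilyloxy)phenyl]ethenyl}oxytrimethylsilane | C=C(O[Si](C)(C)C)c1c(O[Si](C)(C)C)cc(O[Si](C)(C)C(C)(C)C)cc1O[Si](C)(C)C(C)(C)C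
F2 | step 8 | (3R)-1-[2,4-bis(tert-butyldimethylsilyloxy)-6-(trimethylsilyloxy)phenyl]-3-[4-(methoxymethoxy)-3-(2-methylbut-3-en-2-yloxy)phenyl]-3-(trimethylsilyloxy)propan-1-one | C[Si](C)(C)O[C@H](CC(=O)c1c(O[Si](C)(C)C)cc(O[Si](C)(C)C(C)(C)C)cc1O[Si](C)(C)C(C)(C)C)c1ccc(OCOC)c(OC(C)(C)C=C)c1
F3 | step 8 | (3R)-1-[2,4-bis(tert-butyldimethylsilyloxy)-6-hydroxyphenyl]-3-hydroxy-3-[4-(methoxymethoxy)-3-(2-methylbut-3-en-2-yloxy)phenyl]propan-1-one | O[C@H](CC(=O)c1c(O)cc(O[Si](C)(C)C(C)(C)C)cc1O[Si](C)(C)C(C)(C)C)c1ccc(OCOC)c(OC(C)(C)C=C)c1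
F4 | step 9 | 1-[2,4-bis(tert-butyldimethylsilyloxy)-6-{[4-(methoxymethoxy)-6-(3-methylbut-2-en-1-yl)-5-oxocyclohexa-1,3-dien-1-yl]methoxy}phenyl]ethan-1-one | CC(=O)c1c(OCC2=CC=C(OCOC)C(=O)C2CC=C(C)C)cc(O[Si](C)(C)C(C)(C)C)cc1O[Si](C)(C)C(C)(C)C
F5 | step 9 | 1-[2,4-bis(tert-butyldimethylsilyloxy)-6-{[3-hydroxy-4-(methoxymethoxy)-2-(3-methylbut-2-en-1-yl)phenyl]methoxy}phenyl]ethan-1-one | CC(=O)c1c(OCc2ccc(OCOC)c(O)c2CC=C(C)C)cc(O[Si](C)(C)C(C)(C)C)cc1O[Si](C)(C)C(C)(C)C
F6 | step 9 | 1-[2,4-bis(tert-butyldimethylsilyloxy)-6-{[3-(tert-butyldimethylsilyloxy)-4-(methoxymethoxy)-2-(3-methylbut-2-en-1-yl)phenyl]methoxy}phenyl]ethan-1-one | CC(=O)c1c(OCc2ccc(OCOC)c(O[Si](C)(C)C(C)(C)C)c2CC=C(C)C)cc(O[Si](C)(C)C(C)(C)C)cc1O[Si](C)(C)C(C)(C)C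
F7 | step 9 | 4,4,4-trifluorobutane-1,3-dione derived from F6 by trifluoroacetylation of its methyl group | O=C(CC(=O)C(F)(F)F)c1c(OCc2ccc(OCOC)c(O[Si](C)(C)C(C)(C)C)c2CC=C(C)C)cc(O[Si](C)(C)C(C)(C)C)cc1O[Si](C)(C)C(C)(C)C
F8 | step 9 | 2-diazo-1-[2,4-bis(tert-butyldimethylsilyloxy)-6-{[3-(tert-butyldimethylsilyloxy)-4-(methoxymethoxy)-2-(3-methylbut-2-en-1-yl)phenyl]methoxy}phenyl]ethan-1-one | [N-]=[N+]=CC(=O)c1c(OCc2ccc(OCOC)c(O[Si](C)(C)C(C)(C)C)c2CC=C(C)C)cc(O[Si](C)(C)C(C)(C)C)cc1O[Si](C)(C)C(C)(C)C
F9 | step 9 | rhodium carbenoid of F8 (ligand shell of Rh2(PTTL)4 left out of the SMILES) | [Rh]=CC(=O)c1c(OCc2ccc(OCOC)c(O[Si](C)(C)C(C)(C)C)c2CC=C(C)C)cc(O[Si](C)(C)C(C)(C)C)cc1O[Si](C)(C)C(C)(C)C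
F10 | step 9 | (2S)-5,7-bis(tert-butyldimethylsilyloxy)-2-[3-(tert-butyldimethylsilyloxy)-4-(methoxymethoxy)-2-(3-methylbut-2-en-1-yl)phenyl]chroman-4-one | CC(C)=CCc1c([C@@H]2CC(=O)c3c(O[Si](C)(C)C(C)(C)C)cc(O[Si](C)(C)C(C)(C)C)cc3O2)ccc(OCOC)c1O[Si](C)(C)C(C)(C)C
F11 | step 3 | 4-(methoxymethoxy)-3-(2-methylbut-3-yn-2-yloxy)benzaldehyde | C#CC(C)(C)Oc1cc(C=O)ccc1OCOC
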